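**Strategy.** The tetrahydrofuran ring (O1, C2–C5) has no substituent on C5, an OCH2 carbon, so the C4–C5 bond is made as an enol-ether double bond. Ring-closing metathesis of an O1-vinyl ether with a methylene group on C4 closes the five-membered ring in one operation and leaves C4 trigonal for a later face-selective hydrogenation. The precursor is the vinyl ether of an Evans syn-aldol-derived homoallylic alcohol in which C2 and C3 already have the target configuration, C9 is a bulky triisopropylsilyl ether and the phenol is a benzyl ether.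

Key step: step 7

Assumption (remark on the chemistry): ring atoms are numbered O1, C2 (guaiacyl-bearing), C3 (bearing C9, the CH2OH carbon), C4 (bearing the veratryl CH2) and C5 (OCH2), the target being 2S,3R,4R (2,3-trans, 3,4-cis); C9 is carried as a triisopropylsilyl ether because a larger silyl group should shield the C3 face of the C4=C5 bond better in step 8 and silylate the primary hydroxyl more selectively in step 5.

Step 1
Reactants: 1 3,4-dimethoxybenzyl chloride; 2 diketene (4-methyleneoxetan-2-one)
Product: 4 4-(3,4-dimethoxyphenyl)-3-methylenebutanoic acid, via veratrylmagnesium chloride 3 (not isolated)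
Conditions: Mg turnings, THF, 0 °C (slow addition of 1); then 2, NiCl2 (5 mol%), THF, −20 °C → rt; aq HCl
Reagents that add atoms: none
Why: Magnesium insertion gives the benzylic Grignard reagent, which in the nickel-catalysed ring-opening of diketene (cross-coupling at the vinylic C–O bond of the β-lactone) should be delivered to the alkene carbon and leave the carboxylate untouched, giving the 3-methylene acid after acidification.

Step 2
Reactants: 4 4-(3,4-dimethoxyphenyl)-3-methylenebutanoic acid; 5 (S)-4-benzyl-2-oxazolidinone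
Product: 7 (S)-4-benzyl-3-[4-(3,4-dimethoxyphenyl)-3-methylenebutanoyl]oxazolidin-2-one, via mixed pivalic anhydride 6 (not isolated)
Conditions: t-BuCOCl, Et3N, THF, −20 °C; then 5, LiCl, −20 °C → rt
Reagents that add atoms: none
Why: N-Acylation of the oxazolidinone through the mixed pivalic anhydride (auxiliary attachment with Et3N/LiCl) uses only weak base, so the β,γ-double bond should stay out of conjugation.

Step 3
Reactants: 7 (S)-4-benzyl-3-[4-(3,4-dimethoxyphenyl)-3-methylenebutanoyl]oxazolidin-2-one; 8 O-benzylvanillin (4-benzyloxy-3-methoxybenzaldehyde)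
Product: 11 (S)-4-benzyl-3-[(2S,3S)-3-(4-benzyloxy-3-methoxyphenyl)-2-[3-(3,4-dimethoxyphenyl)prop-1-en-2-yl]-3-hydroxypropanoyl]oxazolidin-2-one, via dibutylboron dienolate 9 (not isolated), via boron aldolate 10 (not isolated)
Conditions: Bu2BOTf, iPr2NEt, CH2Cl2, −78 → 0 °C; 8, −78 → 0 °C; then pH 7 buffer, MeOH, H2O2, 0 °C
Reagents that add atoms: none
Why: Evans boron syn-aldol reaction: soft enolisation gives the (Z)-dienolate, which should react at its α-carbon through a Zimmerman–Traxler chair on the face remote from the auxiliary benzyl group, setting the carbinol carbon (future C2) and the α-carbon (future C3) with syn relative configuration, the arrangement that becomes 2,3-trans in the ring.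

Step 4
Reactants: 11 the syn-aldol imide
Product: 12 (1S,2R)-1-(4-benzyloxy-3-methoxyphenyl)-2-[3-(3,4-dimethoxyphenyl)prop-1-en-2-yl]propane-1,3-diol
Conditions: LiBH4, MeOH (1.1 equiv), THF, 0 °C; aqueous work-up
Reagents that add atoms: none
Why: Reductive cleavage of the imide with LiBH4 reduces the exocyclic carbonyl to the primary alcohol (C9) and releases the auxiliary, under conditions that should leave the alkene, the benzyl ether and the C3 configuration alone.

Step 5
Reactants: 12 the 1,3-diol
Product: 13 (1S,2R)-1-(4-benzyloxy-3-methoxyphenyl)-2-[3-(3,4-dimethoxyphenyl)prop-1-en-2-yl]-3-(triisopropylsilyloxy)propan-1-ol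
Conditions: iPr3SiCl, imidazole, DMF, 0 °C → rt
Reagents that add atoms: triisopropylsilyl chloride, CC(C)[Si](Cl)(C(C)C)C(C)C
Why: Chemoselective silylation: the bulky silyl chloride should react at the unhindered primary hydroxyl much faster than at the secondary benzylic one, which stays free for vinylation.

Step 6
Reactants: 13 the mono-silylated homoallylic alcohol
Product: 14 triisopropyl{[(2R,3S)-3-(4-benzyloxy-3-methoxyphenyl)-2-[3-(3,4-dimethoxyphenyl)prop-1-en-2-yl]-3-(vinyloxy)propyl]oxy}silane (the O-vinyl ether of 13)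
Conditions: [Ir(cod)Cl]2 (2 mol%), Na2CO3, vinyl acetate, toluene, 100 °C; chromatography on Et3N-deactivated silica
Reagents that add atoms: vinyl acetate, CC(=O)OC=C
Why: Iridium-catalysed transfer vinylation of an alcohol with vinyl acetate runs under basic conditions that the acid-labile electron-rich benzylic position should tolerate, and it makes the O–vinyl bond without breaking the C2–O bond, so C2 keeps its configuration.

Step 7
Reactants: 14 the O-vinyl ether
Product: 15 (2S,3R)-2-(4-benzyloxy-3-methoxyphenyl)-4-(3,4-dimethoxybenzyl)-3-[(triisopropylsilyloxy)methyl]-2,3-dihydrofuran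
Conditions: Mo(=CHCMe2Ph)(=N-2,6-iPr2C6H3)[OCMe(CF3)2]2 (10 mol%), C6H6 (0.01 M), 25 → 60 °C, Ar, rigorously dry
Reagents that add atoms: none
Why: The molybdenum alkylidene should exchange with the unhindered O-vinyl group to place the metal on C5, this alkylidene adds across the C4 exo-methylene in an intramolecular [2+2] cycloaddition, and cycloreversion of the metallacyclobutane releases the C4=C5 enol ether and Mo=CH2, which carries the chain with loss of ethene. The closest known reaction type is molybdenum-catalysed ring-closing metathesis of acyclic olefinic enol ethers to cyclic enol ethers, including closures onto 1,1-disubstituted alkenes. The 2,3-dihydrofuran ring (O1, C2, C3, C4, C5) is closed as a five-membered ring by joining the two alkene termini of a 1,6-diene. No stereocentre is created, and C2 and C3 are untouched because the catalyst breaks no bond at either carbon. The step needs ring closure to beat intermolecular metathesis, which high dilution, the ease of five-membered closure and the poor cross-metathesis reactivity of the 1,1-disubstituted alkene should secure, and the silyl and benzyl ethers leave no protic group to destroy the oxophilic catalyst.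

Step 8
Reactants: 15 the 2,3-dihydrofuran
Product: 16 4-[(2S,3R,4R)-4-(3,4-dimethoxybenzyl)-3-[(triisopropylsilyloxy)methyl]tetrahydrofuran-2-yl]-2-methoxyphenol
Conditions: H2 (1 atm), 10% Pd/C, EtOAc, rt, stopped when 15 and the benzyl ether are consumed
Reagents that add atoms: none
Why: Heterogeneous catalytic hydrogenation should add hydrogen syn to the C4=C5 enol ether from the ring face opposite the adjacent C3 silyloxymethyl group, which places the veratryl CH2 cis to C9 (C4 = R), and the same catalyst cleaves the aryl benzyl ether by hydrogenolysis.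

Step 9
Reactants: 16 the silyl-protected tetrahydrofuran
Product: 17 4'-O-methyllariciresinol, 4-[(2S,3R,4R)-4-(3,4-dimethoxybenzyl)-3-(hydroxymethyl)tetrahydrofuran-2-yl]-2-methoxyphenol
Conditions: Bu4NF, THF, 0 °C → rt; aq NH4Cl
Reagents that add atoms: none
Why: Fluoride-mediated desilylation, driven by Si–F bond formation, should free the C9 hydroxyl without touching any stereocentre.

**Compound list**

1 | 3,4-dimethoxybenzyl chloride | COc1ccc(CCl)cc1OC | starting material
2 | diketene (4-methyleneoxetan-2-one) | C=C1CC(=O)O1 | starting material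
3 | 3,4-dimethoxybenzylmagnesium chloride (veratrylmagnesium chloride) | COc1ccc(C[Mg]Cl)cc1OC | intermediate
4 | 4-(3,4-dimethoxyphenyl)-3-methylenebutanoic acid | COc1ccc(CC(=C)CC(=O)O)cc1OC | intermediate
5 | (S)-4-benzyl-2-oxazolidinone | O=C1N[C@@H](Cc2ccccc2)CO1 | starting material
6 | 4-(3,4-dimethoxyphenyl)-3-methylenebutanoic pivalic anhydride | COc1ccc(CC(=C)CC(=O)OC(=O)C(C)(C)C)cc1OC | intermediate
7 | (S)-4-benzyl-3-[4-(3,4-dimethoxyphenyl)-3-methylenebutanoyl]oxazolidin-2-one | COc1ccc(CC(=C)CC(=O)N2[C@@H](Cc3ccccc3)COC2=O)cc1OC | intermediate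
8 | O-benzylvanillin (4-benzyloxy-3-methoxybenzaldehyde) | COc1cc(C=O)ccc1OCc1ccccc1 | starting material
9 | dibutylboron (Z)-dienolate of 7 | CCCCB(CCCC)O/C(=C\C(=C)Cc1ccc(OC)c(OC)c1)N1[C@@H](Cc2ccccc2)COC1=O | intermediate
10 | O-dibutylboryl aldolate of 11 | COc1cc([C@@H](OB(CCCC)CCCC)[C@@H](C(=O)N2[C@@H](Cc3ccccc3)COC2=O)C(=C)Cc2ccc(OC)c(OC)c2)ccc1OCc1ccccc1 | intermediate
11 | (S)-4-benzyl-3-[(2S,3S)-3-(4-benzyloxy-3-methoxyphenyl)-2-[3-(3,4-dimethoxyphenyl)prop-1-en-2-yl]-3-hydroxypropanoyl]oxazolidin-2-one | COc1cc([C@@H](O)[C@@H](C(=O)N2[C@@H](Cc3ccccc3)COC2=O)C(=C)Cc2ccc(OC)c(OC)c2)ccc1OCc1ccccc1 | intermediate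
12 | (1S,2R)-1-(4-benzyloxy-3-methoxyphenyl)-2-[3-(3,4-dimethoxyphenyl)prop-1-en-2-yl]propane-1,3-diol | COc1cc([C@@H](O)[C@@H](CO)C(=C)Cc2ccc(OC)c(OC)c2)ccc1OCc1ccccc1 | intermediate
13 | (1S,2R)-1-(4-benzyloxy-3-methoxyphenyl)-2-[3-(3,4-dimethoxyphenyl)prop-1-en-2-yl]-3-(triisopropylsilyloxy)propan-1-ol | COc1cc([C@@H](O)[C@@H](CO[Si](C(C)C)(C(C)C)C(C)C)C(=C)Cc2ccc(OC)c(OC)c2)ccc1OCc1ccccc1 | intermediate
14 | triisopropyl{[(2R,3S)-3-(4-benzyloxy-3-methoxyphenyl)-2-[3-(3,4-dimethoxyphenyl)prop-1-en-2-yl]-3-(vinyloxy)propyl]oxy}silane | COc1cc([C@@H](OC=C)[C@@H](CO[Si](C(C)C)(C(C)C)C(C)C)C(=C)Cc2ccc(OC)c(OC)c2)ccc1OCc1ccccc1 | intermediate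
15 | (2S,3R)-2-(4-benzyloxy-3-methoxyphenyl)-4-(3,4-dimethoxybenzyl)-3-[(triisopropylsilyloxy)methyl]-2,3-dihydrofuran | COc1cc([C@H]2OC=C(Cc3ccc(OC)c(OC)c3)[C@@H]2CO[Si](C(C)C)(C(C)C)C(C)C)ccc1OCc1ccccc1 | intermediate
16 | 4-[(2S,3R,4R)-4-(3,4-dimethoxybenzyl)-3-[(triisopropylsilyloxy)methyl]tetrahydrofuran-2-yl]-2-methoxyphenol | COc1cc([C@H]2OC[C@H](Cc3ccc(OC)c(OC)c3)[C@@H]2CO[Si](C(C)C)(C(C)C)C(C)C)ccc1O | intermediate
17 | 4'-O-methyllariciresinol | COc1cc([C@H]2OC[C@H](Cc3ccc(OC)c(OC)c3)[C@@H]2CO)ccc1O | target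

**Step count.** Total: 9 steps. Longest linear sequence: 9 steps (1 → 17); compounds 2, 5 and 8 enter as purchased materials.

**Steps most likely to fail**

Step 7 (ring-closing metathesis). The catalyst may be diverted into a slowly turning alkoxy-substituted alkylidene or decompose before it engages the hindered 1,1-disubstituted alkene, so that closure stalls or intermolecular metathesis takes over. The fallback sets out from alcohol 13 and comes back at dihydrofuran 15, building the O1–C5 bond through a lactol instead of a metathesis. Hydroboration–oxidation of the exo-methylene group (9-BBN, THF; then NaOH, H2O2) should give the 1,4-diol F1 as a mixture of C4 epimers, which is of no consequence. Primary-selective oxidation with TEMPO and PhI(OAc)2 lets the hydroxy aldehyde close and oxidise on to the γ-lactone F2. Reduction with iBu2AlH at −78 °C gives the lactol F3, and dehydration with MsCl and Et3N removes the C5 hydroxyl and the C4 hydrogen to give 15.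

Step 8 (hydrogenation). Facial discrimination at C4 may be insufficient, because the C2 aryl group lies on the face opposite the C3 side chain, and hydrogenolysis of the benzylic C2–O1 ring bond may compete before the benzyl ether is gone. The fallback sets out from alcohol 13 and comes back at 16, setting C4 by enolate protonation instead of alkene hydrogenation. The diol F1 and lactone F2 are made as above. Deprotonation of F2 with LiN(iPr)2 in THF at −78 °C and quenching of the enolate with 2,6-di-tert-butyl-4-methylphenol should protonate C4 on the face away from the C3 side chain and give the 3,4-cis lactone F4. LiAlH4 reduces it to the diol F5, TsCl in pyridine sulfonylates the primary hydroxyl to the monotosylate F6, and NaH in THF closes the ring by displacement at C5 to the tetrahydrofuran benzyl ether F7. A short hydrogenolysis (H2, Pd/C, EtOAc) of this saturated compound then gives 16.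

Step 6 (O-vinylation). Vinyl transfer to the hindered benzylic hydroxyl may be slow, with competing O-acetylation or iridium hydride-induced migration of the exo-methylene double bond. The fallback sets out from alcohol 13 and comes back at vinyl ether 14, making the vinyl group by carbonyl methylenation instead of vinyl transfer. Formylation with acetic formic anhydride and pyridine gives the formate F8, and Tebbe methylenation of the formyl carbonyl with Cp2Ti(μ-Cl)(μ-CH2)AlMe2 in THF/toluene with pyridine (−40 °C → rt) gives 14.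

**Further compounds**

F1 | step 7 | (1S,2R)-1-(4-benzyloxy-3-methoxyphenyl)-3-(3,4-dimethoxybenzyl)-2-[(triisopropylsilyloxy)methyl]butane-1,4-diol, both C3 epimers | COc1cc([C@@H](O)[C@@H](CO[Si](C(C)C)(C(C)C)C(C)C)C(CO)Cc2ccc(OC)c(OC)c2)ccc1OCc1ccccc1
F2 | step 7 | (4R,5S)-5-(4-benzyloxy-3-methoxyphenyl)-3-(3,4-dimethoxybenzyl)-4-[(triisopropylsilyloxy)methyl]dihydrofuran-2(3H)-one, both C3 epimers | COc1cc([C@H]2OC(=O)C(Cc3ccc(OC)c(OC)c3)[C@@H]2CO[Si](C(C)C)(C(C)C)C(C)C)ccc1OCc1ccccc1
F3 | step 7 | (4R,5S)-5-(4-benzyloxy-3-methoxyphenyl)-3-(3,4-dimethoxybenzyl)-4-[(triisopropylsilyloxy)methyl]tetrahydrofuran-2-ol, epimers at C2 and C3 | COc1cc([C@H]2OC(O)C(Cc3ccc(OC)c(OC)c3)[C@@H]2CO[Si](C(C)C)(C(C)C)C(C)C)ccc1OCc1ccccc1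
F4 | step 8 | (3R,4R,5S)-5-(4-benzyloxy-3-methoxyphenyl)-3-(3,4-dimethoxybenzyl)-4-[(triisopropylsilyloxy)methyl]dihydrofuran-2(3H)-one | COc1cc([C@H]2OC(=O)[C@H](Cc3ccc(OC)c(OC)c3)[C@@H]2CO[Si](C(C)C)(C(C)C)C(C)C)ccc1OCc1ccccc1
F5 | step 8 | (1S,2R,3R)-1-(4-benzyloxy-3-methoxyphenyl)-3-(3,4-dimethoxybenzyl)-2-[(triisopropylsilyloxy)methyl]butane-1,4-diol | COc1cc([C@@H](O)[C@@H](CO[Si](C(C)C)(C(C)C)C(C)C)[C@H](CO)Cc2ccc(OC)c(OC)c2)ccc1OCc1ccccc1
F6 | step 8 | (2R,3R,4S)-4-(4-benzyloxy-3-methoxyphenyl)-2-(3,4-dimethoxybenzyl)-4-hydroxy-3-[(triisopropylsilyloxy)methyl]butyl 4-methylbenzenesulfonate | COc1cc([C@@H](O)[C@@H](CO[Si](C(C)C)(C(C)C)C(C)C)[C@H](COS(=O)(=O)c2ccc(C)cc2)Cc2ccc(OC)c(OC)c2)ccc1OCc1ccccc1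
F7 | step 8 | (2S,3R,4R)-2-(4-benzyloxy-3-methoxyphenyl)-4-(3,4-dimethoxybenzyl)-3-[(triisopropylsilyloxy)methyl]tetrahydrofuran | COc1cc([C@H]2OC[C@H](Cc3ccc(OC)c(OC)c3)[C@@H]2CO[Si](C(C)C)(C(C)C)C(C)C)ccc1OCc1ccccc1
F8 | step 6 | (1S,2R)-1-(4-benzyloxy-3-methoxyphenyl)-2-[3-(3,4-dimethoxyphenyl)prop-1-en-2-yl]-3-(triisopropylsilyloxy)propyl formate | COc1cc([C@@H](OC=O)[C@@H](CO[Si](C(C)C)(C(C)C)C(C)C)C(=C)Cc2ccc(OC)c(OC)c2)ccc1OCc1ccccc1
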